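The target is a centrosymmetric α-truxillic cyclobutane (ring A) carrying two N-acyl-5,6-dihydropyridin-2(1H)-one rings (B, B'). In each, N1 joins ring carbon C6H2, ring carbonyl C2 and the exocyclic truxilloyl carbonyl. This imide array is a constitutional isomer of a cyclopent-2-enone oxime O-carboxylate. Everything rests on the N1–C6 bonds. A double Beckmann ring expansion shifts C6 from carbon to nitrogen, closing rings B and B'. The departing truxillate returns as the N-acyl group by a Mumm shift, so one isomerisation delivers both imides. The precursor is the bis[(Z)-cyclopent-2-enone oxime] ester of the solid-state photodimer of 3,4-dimethoxycinnamic acid. It holds no lactam, imide or N–C(sp3) bond.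

Key step: step 4

Remark: the drawn configuration is the achiral, centrosymmetric r-1,c-2,t-3,t-4 (α-truxillic) diastereomer, so only relative configuration has to be set.

Step 1
Reactants: 1 (E)-3,4-dimethoxycinnamic acid (two molecules)
Product: 2 r-1,c-2,t-3,t-4-2,4-bis(3,4-dimethoxyphenyl)cyclobutane-1,3-dicarboxylic acid (α-truxillic type, centrosymmetric)
Conditions: hν (medium-pressure Hg lamp, Pyrex), finely ground crystals of 1 as a stirred aqueous suspension, rt
Reagents that add atoms: none
Why: Topochemical [2+2] photocycloaddition: in the α-type crystal two molecules of 1 lie head-to-tail across an inversion centre with parallel C=C bonds less than 4.2 Å apart, so suprafacial union keeps each aryl/CO2H pair trans and sets all four stereocentres as the centrosymmetric α-truxillic array.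

Step 2
Reactants: 3 cyclopent-2-en-1-one
Product: 4 (Z)-cyclopent-2-en-1-one oxime (OH syn to the vinylic C2–H, anti to C5H2)
Conditions: NH2OH·HCl, NaOAc, MeOH–H2O, 0 °C → rt; SiO2 chromatography (Z isomer kept; E isomer re-equilibrated with cat. HCl/Et2O and recycled)
Reagents that add atoms: hydroxylamine hydrochloride, Cl.NO
Why: Oxime condensation (1,2-addition of NH2OH to the ketone, then dehydration) in acetate buffer should outrun conjugate addition, and the two configurationally stable C=N isomers should be separable on silica, the Z isomer being carried on.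

Step 3
Reactants: 2 α-truxillic-type diacid; 4 (Z)-cyclopent-2-en-1-one oxime (two equivalents)
Product: 5 bis{[(Z)-cyclopent-2-en-1-ylidene]amino} r-1,c-2,t-3,t-4-2,4-bis(3,4-dimethoxyphenyl)cyclobutane-1,3-dicarboxylate (bis oxime ester)
Conditions: DCC (2.2 equiv), DMAP (10 mol %), CH2Cl2–DMF, 0 °C → rt, dark
Reagents that add atoms: none
Why: Steglich-type O-acylation of the oxime hydroxyl (an α-effect nucleophile) runs under near-neutral conditions that should neither epimerise the cyclobutane α-carbons nor invert the C=N geometry.

Step 4
Reactants: 5 bis oxime ester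
Product: 7 target bis-imide CNP0199212.1, via bis(O-acyl lactim) 6 (not isolated)
Conditions: BF3·OEt2 (0.5 equiv, that is 25 mol % per oxime ester), 4 Å MS, ClCH2CH2Cl, 0 → 50 °C, dark
Reagents that add atoms: none
Why: Proposed new method: BF3 bound to the ester carbonyl turns each truxillate into a nucleofuge on nitrogen, and as the N–O bond ionises the ring carbon C5H2 of the cyclopentenone, antiperiplanar to that bond in the Z oxime, shifts from C1 to N and forms the N1–C6 bond (Beckmann rearrangement), the vinyl-conjugated nitrilium/carboxylate contact ion pair then collapsing at carbon to the O-acyl lactim 6. In 6 the six-membered ring holds the nitrogen lone pair syn to the acyloxy group, so a 1,3 O-to-N acyl shift (Mumm rearrangement) gives the imide and frees BF3, which makes the whole step a catalytic isomerisation that runs independently at both ends of 5. The closest known reaction types are the BF3-promoted Beckmann rearrangement of ketoxime carbonates, the Beckmann ring expansion of cyclic enone oximes to α,β-unsaturated lactams and the isoimide-to-imide step of imidoyl chloride/carboxylate, Ugi and Passerini chemistry; new is their fusion, in which the leaving group itself ends as the N-acyl group. Rings B and B' are each closed by a 1,2-shift that expands the five-membered carbocycle to the six-membered azacycle, so no exo/endo attack is involved and the cis C3=C4 bond is carried over unchanged from the cyclopentenone. No stereocentre is formed, and the four cyclobutane centres should be kept because the medium is aprotic, free of base and holds only substoichiometric Lewis acid. The step needs CH2 rather than vinyl migration, secured by the Z geometry of both C=N bonds (anti rule) and backed by the usual preference of cyclic enone oximes for alkyl migration, and it needs capture by the truxillate rather than by an outside nucleophile, secured by the ion pair in a dry, non-nucleophilic solvent.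

Compound list
1 | (E)-3,4-dimethoxycinnamic acid | COc1ccc(/C=C/C(=O)O)cc1OC | starting material
2 | r-1,c-2,t-3,t-4-2,4-bis(3,4-dimethoxyphenyl)cyclobutane-1,3-dicarboxylic acid | COc1ccc([C@H]2[C@H](C(=O)O)[C@H](c3ccc(OC)c(OC)c3)[C@H]2C(=O)O)cc1OC | intermediate
3 | cyclopent-2-en-1-one | O=C1C=CCC1 | starting material
4 | (Z)-cyclopent-2-en-1-one oxime | O/N=C1\C=CCC1 | intermediate
5 | bis{[(Z)-cyclopent-2-en-1-ylidene]amino} ester of 2 | COc1ccc([C@H]2[C@H](C(=O)O/N=C3\C=CCC3)[C@H](c3ccc(OC)c(OC)c3)[C@H]2C(=O)O/N=C2\C=CCC2)cc1OC | intermediate
6 | bis(5,6-dihydropyridin-2-yl) ester of 2 (bis O-acyl lactim, isoimide; not isolated) | COc1ccc([C@H]2[C@H](C(=O)OC3=NCCC=C3)[C@H](c3ccc(OC)c(OC)c3)[C@H]2C(=O)OC2=NCCC=C2)cc1OC | intermediate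
7 | 1,1'-{[r-1,c-2,t-3,t-4-2,4-bis(3,4-dimethoxyphenyl)cyclobutane-1,3-diyl]dicarbonyl}bis[5,6-dihydropyridin-2(1H)-one], CNP0199212.1 | COc1ccc([C@H]2[C@H](C(=O)N3CCC=CC3=O)[C@H](c3ccc(OC)c(OC)c3)[C@H]2C(=O)N2CCC=CC2=O)cc1OC | target

Total step count: 4. Longest linear sequence: 3 steps (1 → 3 → 4, or 2 → 3 → 4).

Steps most likely to fail

Step 4 (Proposed new method).
- Ionisation of an N–O bond with a carboxylate leaving group may be too slow.
- Three processes could then compete: Lewis-acid opening or epimerisation of the donor–acceptor cyclobutane, C=N isomerisation followed by vinyl migration, and hydrolytic loss of the acyl group at the isoimide stage.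
- The fallback uses known chemistry only. It sets out from 4 and 2 and comes back at 7.
- Oxime 4 is sulfonylated (TsCl, Et3N, CH2Cl2, 0 °C) to (Z)-cyclopent-2-en-1-one oxime O-tosylate F1.
- Beckmann rearrangement of F1 in NaHCO3-buffered aqueous acetone should give 5,6-dihydropyridin-2(1H)-one F2.
- Diacid 2 is converted with oxalyl chloride and cat. DMF into the α-truxilloyl dichloride F3.
- F3 N-acylates two equivalents of F2 (Et3N, cat. DMAP, CH2Cl2, 0 °C) to give 7.

Step 2.
- Conjugate addition of hydroxylamine may compete with condensation.
- The Z isomer may form only a small share of the oxime, and the geometry may drift on silica.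
- The fallback removes the geometric question. It sets out from 2 and comes back at 7.
- Commercial cyclopent-3-en-1-one F4 is condensed with NH2OH·HCl/NaOAc to cyclopent-3-en-1-one oxime F5. Its two α-carbons are equivalent, so no E/Z isomers exist.
- DCC/DMAP coupling with 2 gives the bis(cyclopent-3-en-1-ylideneamino) ester F6.
- The rearrangement of step 4 then moves an allylic CH2 to nitrogen and should give the bis(3,6-dihydropyridin-2(1H)-one) imide F7.
- Catalytic DBU in CH2Cl2 at rt shifts both C=C bonds into conjugation to give 7. The doubly activated C3H2 of each lactam is deprotonated far more easily than the cyclobutane α-carbons.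

Step 1.
- The acid may crystallise in a differently packed or light-stable modification.
- Lattice order may be lost at partial conversion, which would stop the reaction.
- The fallback postpones the cycloaddition to the end. It sets out from 1 and comes back at 7.
- Acid 1 is converted with oxalyl chloride and cat. DMF into (E)-3,4-dimethoxycinnamoyl chloride F8.
- F8 N-acylates the lactam 5,6-dihydropyridin-2(1H)-one F2, made from 4 as under step 4, to give the monomeric imide (E)-1-[3-(3,4-dimethoxyphenyl)acryloyl]-5,6-dihydropyridin-2(1H)-one F9.
- Irradiation of crystalline F9 (Pyrex-filtered Hg lamp) should join two antiparallel cinnamoyl C=C bonds head-to-tail and give 7 directly.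

Further compounds
F1 | step 4 | (Z)-cyclopent-2-en-1-one oxime O-tosylate | Cc1ccc(S(=O)(=O)O/N=C2\C=CCC2)cc1
F2 | step 4 | 5,6-dihydropyridin-2(1H)-one | O=C1C=CCCN1
F3 | step 4 | r-1,c-2,t-3,t-4-2,4-bis(3,4-dimethoxyphenyl)cyclobutane-1,3-dicarbonyl dichloride | COc1ccc([C@H]2[C@H](C(=O)Cl)[C@H](c3ccc(OC)c(OC)c3)[C@H]2C(=O)Cl)cc1OC
F4 | step 2 | cyclopent-3-en-1-one (purchased) | O=C1CC=CC1
F5 | step 2 | cyclopent-3-en-1-one oxime | ON=C1CC=CC1
F6 | step 2 | bis(cyclopent-3-en-1-ylideneamino) ester of 2 | COc1ccc([C@H]2[C@H](C(=O)ON=C3CC=CC3)[C@H](c3ccc(OC)c(OC)c3)[C@H]2C(=O)ON=C2CC=CC2)cc1OC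
F7 | step 2 | bis(3,6-dihydropyridin-2(1H)-one) imide of 2 | COc1ccc([C@H]2[C@H](C(=O)N3CC=CCC3=O)[C@H](c3ccc(OC)c(OC)c3)[C@H]2C(=O)N2CC=CCC2=O)cc1OC
F8 | step 1 | (E)-3,4-dimethoxycinnamoyl chloride | COc1ccc(/C=C/C(=O)Cl)cc1OC
F9 | step 1 | (E)-1-[3-(3,4-dimethoxyphenyl)acryloyl]-5,6-dihydropyridin-2(1H)-one | COc1ccc(/C=C/C(=O)N2CCC=CC2=O)cc1OC
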